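- Early times are where the rates of a flask can be read, so the recipes, the earlier runs and the questions stand first.

| flask | substrate | coupling partner | free catalyst | remark | time |
|---|---|---|---|---|---|
| Friday's | 0.19 M | 0.228 M | 0.95 mM | run made earlier |  |
| Wednesday's | 0.19 M | 0.228 M | 1.4 mM | run made earlier |  |
| dawn | 0.19 M (fed, over 30 min) | 0.228 M | 0.95 mM | all else is in the flask from the start; the feed brings no volume worth counting | 40 min |
| summer | 0.19 M | 0.228 M (fed, over 30 min) | 0.95 mM | all else is in the flask from the start; the feed brings no volume worth counting | 40 min |
| winter | 0.19 M (fed, over 8.0 min) | 0.228 M | 0.95 mM | all else is in the flask from the start; the feed brings no volume worth counting | 40 min |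
| dusk | 0.19 M | 0.228 M | 0.95 mM | everything together at the start | 40 min |

| run | time / min | target / % | side product / % | substrate / % |
|---|---|---|---|---|
| Friday's | 6.00 | 15 | 2 | 37 |
| Friday's | 12.0 | 33 | 4 | 12 |
| Friday's | 20.0 | 46 | 5 | 9 |
| Friday's | 25.0 | 55 | 8 | 7 |
| Wednesday's | 1.50 | 4 | 0 | 74 |
| Wednesday's | 4.00 | 14 | 4 | 41 |
| Wednesday's | 8.00 | 35 | 3 | 12 |
| Wednesday's | 12.0 | 48 | 8 | 6 |

(each reading ± 2 percentage points)

- a species is counted by the substrate in it: one idle adduct counts as two
- amounts and yields of target count idle adduct too
- what may be going on: substrate + free catalyst -> free catalyst + open intermediate; free catalyst + open intermediate <-> catalyst intermediate; coupling partner + catalyst intermediate <-> free catalyst + target; open intermediate -> side product; substrate + target <-> idle adduct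
- in an amount of target, one idle adduct counts as one target

1. the best flask by share of target in target plus side product; "all alike" if 1.5 percentage points covers them all (dawn / summer / winter / dusk / all alike)
2. share of target in target plus side product at the end, dawn
3. share of target in target plus side product at the end, summer
4. share of target in target plus side product at the end, winter
5. share of target in target plus side product at the end, dusk

- Friday's run has the charges of dusk. Up to 12.0 min it made target at 0.0275 min⁻¹ of the charge, as read with its scatter.
- From 12.0 min to 25.0 min Friday's target rate was 0.0169 min⁻¹, slower by a factor of 0.615. Applying that factor once more gives 0.0104 min⁻¹ for the later stretch, which is an assumption of this reckoning.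
- Friday's side product rate barely moved: 0.00333 min⁻¹ up to 12.0 min and 0.00320 min⁻¹ up to 25.0 min. So the share of target in target plus side product, the selectivity, falls as the flask ages.
- In this reckoning a steady feed of substrate delays that ageing. In dawn, the substrate has spent on average 25.0 min in the flask at the reading; this is its mean age.
- Dawn is therefore taken as Friday's run read at 25.0 min, with a share of 87.3%.
- Dusk ages the full 40 min: target 70.6%, side product 12.8%, share 84.7%.
- Winter's mean age is 36.0 min, which gives a share of 85.2%.
- Summer feeds coupling partner, which the step to open intermediate does not use. Side product is therefore taken at 12.8%, while target follows the partner's mean age, 25.0 min, for a share of 81.1%. Dawn comes out best.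
- The forecast gave 87%, 86%, 87% and 87% for dawn, summer, winter and dusk, and all alike, holding that “the split depends on free catalyst, not on how much intermediate is present”, which differs from this reckoning.
- The simulation gives 87.5%, 80.1%, 85.1% and 84.2% in that order, with dawn best. Summer's gap from the reckoning, 1 percentage point, is the widest.

    substrate + free catalyst → free catalyst + open intermediate (k = 3.00 M⁻¹ s⁻¹)
    free catalyst + open intermediate ⇌ catalyst intermediate (K = 12.0 M⁻¹, k = 2.00 M⁻¹ s⁻¹)
    coupling partner + catalyst intermediate ⇌ free catalyst + target (K = 2.60, k = 4.60 M⁻¹ s⁻¹)
    open intermediate → side product (k = 1.60 × 10⁻⁴ s⁻¹)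
    substrate + target ⇌ idle adduct, settled at all times (K = 12.0 M⁻¹)

- The neighbouring flask is dawn with coupling partner cut to 0.091 M, a factor of 0.399 on the charge. Its mean age stays 25.0 min, so side product reckons at 8.00%. With target scaled by that factor, target reckons at 22.0%, for a share of 73.3%. The simulated neighbouring flask holds target 32.2% and side product 9.28%, a share of 77.6%.

The numbers in the tables are simulated with made-up constants; noise was put on by code.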